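## Structural features

The target is a flavone: a benzene ring (ring A) fused to a 4H-pyran-4-one (ring C), with a 3,4-dimethoxyphenyl group (ring B) on C2. It has no stereocentre and is achiral, so every chiral intermediate can be used as a racemate. Ring A is fully substituted, with methoxy groups at C5, C6 and C8, the only free hydroxyl at C7, the ring oxygen O1 on C8a and the carbonyl carbon C4 on C4a, which makes five contiguous oxygens and one carbon substituent on one benzene ring. The fragile points are the 5-methoxy group peri to the C4 carbonyl (cleaved first by chelating Lewis acids), the C2=C3 bond of the pyranone (open to hydrogenation and to nucleophilic ring opening), and the electron-rich ring A phenol (prone to oxidation). The real difficulty is the regiodefined pentaoxygenation of ring A with the C7 oxygen distinguished from its two methoxy neighbours. The key step exploits this pattern: C8a, C6, C7 and C8 with their oxygens map onto C1, C2, C3 and C4 of a trialkoxycyclobutenone, and C4a and C5 map onto the two carbons of a methoxyalkyne. Every oxygen is thus delivered in place, and a benzyl ether on the cyclobutenone marks C7.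

## Logic of the disconnections

21 to 20: the C7 oxygen is given back its benzyl group, so the O–CH2Ph bond is the one that the last forward step cleaves. The lone hydroxyl has to be told apart from four methyl ethers, and a benzyl ether carried from the start avoids any late selective methylation. The forward step must remove benzyl without reducing C2=C3 and without a Lewis acid that would attack the 5-methoxy group.

20 to 17: the O1–C2 bond of ring C is cut and C4 is taken back to the carbinol level, passing through 19 and 18. An ortho-hydroxyaryl ynone is the open-chain equivalent of the pyranone, and its carbinol is what survives a ketene-based ring synthesis. This removes ring C and leaves a phenol with a three-carbon side chain. The forward step needs an oxidant that takes the activated carbinol but spares the phenol, and a closure that goes 6-endo and not 5-exo; routing it through 19 secures the latter.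

17 to 16: the O–Si bond is restored. The carbinol must be masked while a ketene is present, and a silyl ether is the least ionisable mask at this doubly activated position. Removal has to be buffered so that the ortho-hydroxybenzylic system is not pushed toward a quinone methide.

16 to 4 plus 11: the bonds C4a–C8a, C5–C6 and C8–C8a are cut. The ring falls into a four-carbon unit carrying four of its oxygens and a two-carbon unit carrying the fifth, so no oxygen has to be introduced onto an aromatic ring. The atom count (C13H14O4 plus C20H28O4Si equals C33H42O8Si) and the atom map (C1 to C4 of 4 become C8a, C6, C7, C8; the alkyne carbons of 11 become C4a and C5) show 4, 11 and 16 to be mutually consistent. The forward cascade needs a regioselective ketene–alkyne union and selection of the ynol ether over the arylalkyne. The ynol ether in 11 is methyl so that no retro-ene loss of an alkene can occur on heating.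

11 to 10 to 7 plus 8: the O–Si bond and then the C–C bond between the carbinol carbon and the ynol ether are cut. This is an acetylide–aldehyde addition and yields two simple pieces. Because 10 is an acid-labile 3-hydroxy ynol ether, the forward steps use a neutral work-up and immediate silylation.

7 to 5: the C–CHO bond is cut, which is a formylation of a terminal alkyne through 6.

4 to 3: the C3–O bond to benzyl is cut. In 3 only C3 is the β-carbon of a vinylogous ester, so the marker for C7 enters where differentiation is intrinsic. The exchange is run under base and not acid, because acid would ionise the C4–O bond and collapse the ring to a cyclobutenedione. Since C1 and C3 are both bonded to C2 and C4, hydrolysis of 3 would give a symmetric vinylogous acid whose O-benzylation can only lead to 4; this is the reserve route.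

3 to 2 to 1: the O–CH3 bond at C4 and then the C4–H bond are cut. This leads back to the symmetric 1, in which one hydride addition both desymmetrises the ring and creates the future C8. The forward steps must stop at mono-addition and stay away from acid.

## Other disconnections considered

Alternative 1: The cut is at the two aryl C–O bonds C6–OMe and C8–OMe of a complete flavone, so that 6,8-dibromo-2-(3,4-dimethoxyphenyl)-5,7-dihydroxy-4H-chromen-4-one A1 would be converted into 2-(3,4-dimethoxyphenyl)-5,7-dihydroxy-6,8-dimethoxy-4H-chromen-4-one A2.
- Forward key step: the dibromide A1 heated with NaOMe and CuBr in DMF should undergo twofold copper-mediated methanolysis of its aryl bromides to give A2 without closing a ring.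
- In its favour: the skeleton of A1 comes from classical chemistry of 1,3,5-trioxygenated benzenes, the bromination at C6 and C8 that leads to A1 is exhaustive and needs no regiocontrol, and every reaction type is established.
- Against it here: A2 has free hydroxyls at C5 and C7, whereas the target needs C5 methylated and C7 free. The chelated 5-hydroxyl is the less reactive one, so benzylation at O7, forced methylation at O5 and hydrogenolysis would have to follow. Copper insertion into an electron-rich bis-phenoxide should be slow, reductive loss of bromine competes, and the pyranone must survive hot methoxide.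
- Comparison: on structure the chosen plan is ahead, since each oxygen arrives in final form and only one deprotection remains. On mechanism Alternative 1 is the better plan, since it uses only precedented reactions while the chosen plan rests on an untested cascade. On step economy the two are about equal, with a possible small advantage to Alternative 1.

Alternative 2: The cut is at O1–C8a, C4–C4a and O1–C2, so ring C would be made in one operation from 5-(benzyloxy)-3,4-dimethoxy-2-(trimethylsilyl)phenyl trifluoromethanesulfonate A3 and 3-(3,4-dimethoxyphenyl)prop-2-ynoic acid A4 to give 7-(benzyloxy)-2-(3,4-dimethoxyphenyl)-5,6-dimethoxy-4H-chromen-4-one A5.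
- Forward key step: CsF should release the aryne from A3 by 1,2-elimination in the presence of the carboxylate of A4. The carboxylate oxygen should add at the future C8a, remote from the methoxy group, and the aryl anion at the future C4a should take the acyl carbon. The resulting ortho-hydroxyaryl ynone should close by oxa-Michael addition to A5.
- In its favour: ring C forms at the right oxidation level with no protecting-group or redox steps, which is better than steps 8 and 9 of the chosen plan. Regiochemistry follows from the inductive effect of the neighbouring methoxy group, the insertion is a known reaction type, and A4 is a simple acid one carboxylation away from a commercial arylalkyne.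
- Against it here: A5 carries hydrogen at C8. The missing methoxy group would need debenzylation, bromination ortho to the 7-hydroxyl and copper methanolysis on a flavone with other reactive positions (C3, ring B). The aryne precursor A3 itself needs a multistep synthesis, and 5-exo closure to an aurone is possible.
- Comparison: on structure the chosen plan is ahead, because Alternative 2 leaves ring A one oxygen short. On mechanism Alternative 2 has the better precedent. On step economy its key step is the more economical, but the whole route should be equal or longer.

Alternative 3: The cut is at O1–C8a only, so that 1-[4-(benzyloxy)-2,6-dibromo-3,5-dimethoxyphenyl]-3-(3,4-dimethoxyphenyl)propane-1,3-dione A6 would close to 7-(benzyloxy)-5-bromo-2-(3,4-dimethoxyphenyl)-6,8-dimethoxy-4H-chromen-4-one A7.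
- Forward key step: the diketone A6 under CuI, 1,10-phenanthroline and K2CO3 should undergo intramolecular Ullmann-type O-arylation. The enol oxygen displaces one of two equivalent ortho bromides and gives A7 with ring C closed.
- In its favour: the mirror-symmetric ring A of A6 comes from a cheap symmetric 3,4,5-trioxygenated benzoic acid derivative, and the two bromides are equivalent, so no regiochemical question arises. The bromide left in A7 sits at C5, peri to the carbonyl and activated for later displacement by methoxide.
- Against it here: the aryl ketone flanked by two ortho bromides is hindered and twisted, which burdens both the acylation that makes A6 and the planar arrangement needed for O-arylation. Methoxide at C5 of A7 competes with attack at C2 and opening of the pyranone, and two steps remain after the key step.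
- Comparison: on structure the plans are equal, since both carry all five ring A positions in defined form and end with the same hydrogenolysis. On mechanism Alternative 3 is better, using known reaction types only. On step economy it is probably equal or slightly shorter. The chosen plan offers a convergent union of two three-step fragments and avoids copper chemistry at doubly ortho-substituted carbons.

Key step: step 7

Assumption: compounds 2 to 4, 10, 11, 16 and 17 are handled as racemates, because each of their single stereocentres is erased before the achiral target.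

## Route

Step 1
Reactants: 1 dimethyl squarate (3,4-dimethoxycyclobut-3-ene-1,2-dione)
Product: 2 4-hydroxy-2,3-dimethoxycyclobut-2-en-1-one (racemic)
Conditions: LiAlH(OtBu)3 (1.1 equiv), THF, −78 → −40 °C; H2O quench, filtration
Reagents that add atoms: none
Why: Hydride 1,2-addition to one of the two equivalent ketones of a squarate ester, an established reduction of dialkyl squarates; it should stop after one addition because the remaining carbonyl of 2 is a deactivated vinylogous ester, and the new C4 centre forms as a racemate that later becomes aromatic C8.

Step 2
Reactants: 2 4-hydroxy-2,3-dimethoxycyclobut-2-en-1-one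
Product: 3 2,3,4-trimethoxycyclobut-2-en-1-one (racemic)
Conditions: MeI (10 equiv), Ag2O (1.5 equiv), CaSO4, CH2Cl2, rt, dark
Reagents that add atoms: iodomethane, CI
Why: Purdie methylation is close to neutral, so the secondary hydroxyl should be etherified without acid ionisation at C4 and without base-induced ring cleavage; the stereocentre is not touched.

Step 3
Reactants: 3 2,3,4-trimethoxycyclobut-2-en-1-one
Product: 4 3-(benzyloxy)-2,4-dimethoxycyclobut-2-en-1-one (racemic)
Conditions: BnOH (5 equiv), NaH (0.1 equiv), 4 Å MS, THF, 0 °C → rt
Reagents that add atoms: benzyl alcohol, OCc1ccccc1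
Why: Vinylogous transesterification by conjugate addition–elimination: benzyl oxide adds at C3, the β-carbon of the enone, and methoxide leaves, while the C2 methoxy (α to the carbonyl) and the C4 methoxy (sp3) cannot exchange this way. Excess alcohol and sieves should shift the equilibrium, and base is used because acid would ionise C4–O.

Step 4
Reactants: 5 4-ethynyl-1,2-dimethoxybenzene
Product: 7 3-(3,4-dimethoxyphenyl)prop-2-ynal, via lithium acetylide 6 (not isolated)
Conditions: n-BuLi, THF, −78 °C; DMF, −78 → 0 °C; inverse quench into aq KH2PO4
Reagents that add atoms: N,N-dimethylformamide, CN(C)C=O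
Why: Formylation of a lithium acetylide with DMF; the buffered inverse quench should release the ynal without conjugate addition of the liberated dimethylamine.

Step 5
Reactants: 7 3-(3,4-dimethoxyphenyl)prop-2-ynal; 8 chloroacetaldehyde dimethyl acetal (2-chloro-1,1-dimethoxyethane)
Product: 10 1-(3,4-dimethoxyphenyl)-5-methoxypenta-1,4-diyn-3-ol (racemic), via lithium methoxyacetylide 9 (not isolated)
Conditions: 8 (1.3 equiv), LiNEt2 (3 equiv per 8, from n-BuLi and Et2NH), THF, −78 → 0 °C; then 7, −78 °C; pH 7 buffer, chromatography on Et3N-washed silica
Reagents that add atoms: none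
Why: Two eliminations and a deprotonation of the chloroacetal by the amide base are the established route to lithium alkoxyacetylides, and 9 should add 1,2 to the aldehyde of 7 at −78 °C faster than the liberated diethylamine adds to the ynal. The carbinol centre forms as a racemate, and the neutral work-up avoids Meyer–Schuster rearrangement of the 3-hydroxy ynol ether.

Step 6
Reactants: 10 1-(3,4-dimethoxyphenyl)-5-methoxypenta-1,4-diyn-3-ol
Product: 11 tert-butyl{[1-(3,4-dimethoxyphenyl)-5-methoxypenta-1,4-diyn-3-yl]oxy}dimethylsilane (racemic)
Conditions: TBSCl, imidazole, DMF, 0 °C → rt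
Reagents that add atoms: tert-butyldimethylsilyl chloride, CC(C)(C)[Si](C)(C)Cl
Why: Standard silylation under mildly basic conditions; it caps the hydroxyl that would otherwise acylate the ketene in step 7 and shuts off the Meyer–Schuster pathway.

Step 7
Reactants: 4 3-(benzyloxy)-2,4-dimethoxycyclobut-2-en-1-one; 11 tert-butyl{[1-(3,4-dimethoxyphenyl)-5-methoxypenta-1,4-diyn-3-yl]oxy}dimethylsilane
Product: 16 3-(benzyloxy)-6-[1-(tert-butyldimethylsilyloxy)-3-(3,4-dimethoxyphenyl)prop-2-yn-1-yl]-2,4,5-trimethoxyphenol (racemic), via vinylketene 12 (not isolated), via vinylcyclobutenone adduct 13 (not isolated), via dienylketene 14 (not isolated), via cyclohexadienone 15 (not isolated)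
Conditions: 4 (1.0 equiv), 11 (1.2 equiv), toluene (0.3 M), 110 °C, sealed tube, Ar
Reagents that add atoms: none
Why: Proposed new method: thermal conrotatory four-electron opening of 4 at C1–C4, with the C4 methoxy group turning outward, should give vinylketene 12, whose ketene C=C should add the ynol ether of 11 in a [2+2] cycloaddition to vinylcyclobutenone 13 (bonds C4a–C8a and C5–C6); a second four-electron opening, with the ring methoxy group again outward and the vinyl group therefore inward, should give the cis-dienylketene 14, which closes to cyclohexadienone 15 and tautomerises to phenol 16. The closest known reaction type is the Danheiser benzannulation of cyclobutenones with alkoxy- and silyloxyalkynes, supported by the Moore-type thermal opening of squarate-derived 4-alkoxy-2,3-dialkoxycyclobutenones to ketenes in hot toluene or xylene; the pairing of a 2,3,4-trialkoxycyclobutenone with an ynol ether is the untested part. Ring A is closed as a six-membered carbocycle by thermal disrotatory 6π electrocyclisation of the ketene-terminated triene, which forms C8–C8a. No stereocentre is created in the product, because the sp3 centres of 13 and 15 and C4 of 4 are erased on aromatisation and the carbinol centre of 11 passes through unchanged as a racemate. Regioselectivity is needed in the [2+2] step and is secured by polarity: the oxygen-free alkyne carbon is the nucleophilic terminus and bonds to the electrophilic ketene carbonyl carbon, which puts the side chain next to the new hydroxyl and the methoxy group at C5. Chemoselectivity between the two triple bonds of 11 is secured by the far higher nucleophilicity of the ynol ether over the arylalkyne. The silyl ether keeps the carbinol from trapping the ketene, and the slight excess of 11 limits O-acylation of 16 by 12.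

Step 8
Reactants: 16 3-(benzyloxy)-6-[1-(tert-butyldimethylsilyloxy)-3-(3,4-dimethoxyphenyl)prop-2-yn-1-yl]-2,4,5-trimethoxyphenol
Product: 17 3-(benzyloxy)-6-[3-(3,4-dimethoxyphenyl)-1-hydroxyprop-2-yn-1-yl]-2,4,5-trimethoxyphenol (racemic)
Conditions: TBAF (1.2 equiv), AcOH (1.2 equiv), THF, 0 °C → rt
Reagents that add atoms: none
Why: Fluoride cleavage of the secondary silyl ether; the acetic acid buffer keeps the electron-rich ortho-hydroxybenzylic alcohol from being driven to a quinone methide, and any O-to-O silyl shift is harmless because both oxygens end up free.

Step 9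
Reactants: 17 3-(benzyloxy)-6-[3-(3,4-dimethoxyphenyl)-1-hydroxyprop-2-yn-1-yl]-2,4,5-trimethoxyphenol
Product: 20 7-(benzyloxy)-2-(3,4-dimethoxyphenyl)-5,6,8-trimethoxy-4H-chromen-4-one, via ynone 18 (not isolated), via enaminone 19 (not isolated)
Conditions: MnO2 (10 equiv), CH2Cl2, rt; filter (Celite), evaporate; Et2NH (2 equiv), EtOH, rt → 50 °C
Reagents that add atoms: none
Why: MnO2 should oxidise the benzylic and propargylic carbinol selectively to ynone 18; diethylamine then adds conjugatively to give enaminone 19, and the phenol displaces the amine at the β-carbon by addition–elimination, which enforces the six-membered closure (O1–C2) over 5-exo aurone formation.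

Step 10
Reactants: 20 7-(benzyloxy)-2-(3,4-dimethoxyphenyl)-5,6,8-trimethoxy-4H-chromen-4-one
Product: 21 2-(3,4-dimethoxyphenyl)-7-hydroxy-5,6,8-trimethoxy-4H-chromen-4-one (target, achiral)
Conditions: H2 (1 atm), Pd/C (10 wt % Pd), EtOAc–MeOH, rt
Reagents that add atoms: none
Why: Catalytic hydrogenolysis of the aryl benzyl ether; the methyl ethers are inert and the conjugated C2=C3 bond of the flavone should be reduced much more slowly, so the 7-hydroxyl is freed last with no Lewis acid near the 5-methoxy group.

## Compound list

1 | dimethyl squarate (3,4-dimethoxycyclobut-3-ene-1,2-dione) | COC1=C(OC)C(=O)C1=O | starting material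
2 | 4-hydroxy-2,3-dimethoxycyclobut-2-en-1-one (racemic) | O=C1C(OC)=C(OC)C1O | intermediate
3 | 2,3,4-trimethoxycyclobut-2-en-1-one (racemic) | O=C1C(OC)=C(OC)C1OC | intermediate
4 | 3-(benzyloxy)-2,4-dimethoxycyclobut-2-en-1-one (racemic) | O=C1C(OC)=C(OCc2ccccc2)C1OC | intermediate
5 | 4-ethynyl-1,2-dimethoxybenzene | C#Cc1ccc(OC)c(OC)c1 | starting material
6 | lithium (3,4-dimethoxyphenyl)acetylide | [Li]C#Cc1ccc(OC)c(OC)c1 | intermediate (not isolated)
7 | 3-(3,4-dimethoxyphenyl)prop-2-ynal | O=CC#Cc1ccc(OC)c(OC)c1 | intermediate
8 | chloroacetaldehyde dimethyl acetal (2-chloro-1,1-dimethoxyethane) | COC(CCl)OC | starting material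
9 | lithium methoxyacetylide | [Li]C#COC | intermediate (not isolated)
10 | 1-(3,4-dimethoxyphenyl)-5-methoxypenta-1,4-diyn-3-ol (racemic) | COC#CC(O)C#Cc1ccc(OC)c(OC)c1 | intermediate
11 | tert-butyl{[1-(3,4-dimethoxyphenyl)-5-methoxypenta-1,4-diyn-3-yl]oxy}dimethylsilane (racemic) | COC#CC(O[Si](C)(C)C(C)(C)C)C#Cc1ccc(OC)c(OC)c1 | intermediate
12 | (3Z)-3-(benzyloxy)-2,4-dimethoxybuta-1,3-dien-1-one | O=C=C(OC)/C(OCc1ccccc1)=C/OC | intermediate (not isolated)
13 | 4-[(Z)-1-(benzyloxy)-2-methoxyethenyl]-2-[1-(tert-butyldimethylsilyloxy)-3-(3,4-dimethoxyphenyl)prop-2-yn-1-yl]-3,4-dimethoxycyclobut-2-en-1-one (mixture of racemic diastereomers) | O=C1C(C(O[Si](C)(C)C(C)(C)C)C#Cc2ccc(OC)c(OC)c2)=C(OC)C1(OC)/C(OCc3ccccc3)=C/OC | intermediate (not isolated)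
14 | (3Z,5Z)-5-(benzyloxy)-2-[1-(tert-butyldimethylsilyloxy)-3-(3,4-dimethoxyphenyl)prop-2-yn-1-yl]-3,4,6-trimethoxyhexa-1,3,5-trien-1-one (racemic) | O=C=C(C(O[Si](C)(C)C(C)(C)C)C#Cc1ccc(OC)c(OC)c1)/C(OC)=C(OC)\C(OCc1ccccc1)=C\OC | intermediate (not isolated)
15 | 5-(benzyloxy)-2-[1-(tert-butyldimethylsilyloxy)-3-(3,4-dimethoxyphenyl)prop-2-yn-1-yl]-3,4,6-trimethoxycyclohexa-2,4-dien-1-one (mixture of racemic diastereomers) | O=C1C(C(O[Si](C)(C)C(C)(C)C)C#Cc2ccc(OC)c(OC)c2)=C(OC)C(OC)=C(OCc2ccccc2)C1OC | intermediate (not isolated)
16 | 3-(benzyloxy)-6-[1-(tert-butyldimethylsilyloxy)-3-(3,4-dimethoxyphenyl)prop-2-yn-1-yl]-2,4,5-trimethoxyphenol (racemic) | COc1ccc(C#CC(O[Si](C)(C)C(C)(C)C)c2c(O)c(OC)c(OCc3ccccc3)c(OC)c2OC)cc1OC | intermediate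
17 | 3-(benzyloxy)-6-[3-(3,4-dimethoxyphenyl)-1-hydroxyprop-2-yn-1-yl]-2,4,5-trimethoxyphenol (racemic) | COc1ccc(C#CC(O)c2c(O)c(OC)c(OCc3ccccc3)c(OC)c2OC)cc1OC | intermediate
18 | 1-[4-(benzyloxy)-2-hydroxy-3,5,6-trimethoxyphenyl]-3-(3,4-dimethoxyphenyl)prop-2-yn-1-one | COc1ccc(C#CC(=O)c2c(O)c(OC)c(OCc3ccccc3)c(OC)c2OC)cc1OC | intermediate (not isolated)
19 | (2E)-1-[4-(benzyloxy)-2-hydroxy-3,5,6-trimethoxyphenyl]-3-(diethylamino)-3-(3,4-dimethoxyphenyl)prop-2-en-1-one | CCN(CC)/C(=C/C(=O)c1c(O)c(OC)c(OCc2ccccc2)c(OC)c1OC)c1ccc(OC)c(OC)c1 | intermediate (not isolated)
20 | 7-(benzyloxy)-2-(3,4-dimethoxyphenyl)-5,6,8-trimethoxy-4H-chromen-4-one | COc1ccc(-c2cc(=O)c3c(OC)c(OC)c(OCc4ccccc4)c(OC)c3o2)cc1OC | intermediate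
21 | 2-(3,4-dimethoxyphenyl)-7-hydroxy-5,6,8-trimethoxy-4H-chromen-4-one | COc1ccc(-c2cc(=O)c3c(OC)c(OC)c(O)c(OC)c3o2)cc1OC | target

## Step count and least certain steps

Total step count: 10. Longest linear sequence: 7 steps (steps 1, 2, 3, 7, 8, 9, 10; the branch through steps 4, 5, 6 is equally long).

**Step 7 (key step).**
- What may go wrong: the donor-rich ketene may be too weak an electrophile and reclose or oligomerise before the [2+2] union. The phenol formed may be O-acylated by remaining ketene. The doubly activated benzylic silyl ether may ionise thermally next to the new phenol.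
- Fallback (known chemistry): ring A would be made by classical aromatic substitution. It sets out from 5, used as its lithium acetylide 6, and returns to the route at 17.
- Commercial 4-(benzyloxy)-3,5-dimethoxybenzaldehyde F1 would be dibrominated at the two equivalent positions ortho to the formyl group (Br2, NaOAc, AcOH) to give 4-(benzyloxy)-2,6-dibromo-3,5-dimethoxybenzaldehyde F2.
- Copper-catalysed methanolysis (NaOMe, CuBr, DMF–MeOH, 110 °C) would give 4-(benzyloxy)-2,3,5,6-tetramethoxybenzaldehyde F3.
- Chelation-controlled cleavage of one of the two equivalent ortho methoxy groups (MgI2, Et2O–toluene, 60 °C) would give 4-(benzyloxy)-2-hydroxy-3,5,6-trimethoxybenzaldehyde F4.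
- Addition of 6 (2.2 equiv, THF, −78 → 0 °C) to F4 would then give 17.

**Step 3.**
- What may go wrong: the exchange is an equilibrium and may stall. Alkoxide attack at the carbonyl carbon followed by strain-driven cleavage of the four-membered ring may drain material during long reaction times.
- Fallback: it sets out from 3 and returns at 4. Hydrolysis of the vinylogous ester (LiOH, THF–H2O, 0 °C) would give 3-hydroxy-2,4-dimethoxycyclobut-2-en-1-one F5, precipitated as its silver salt with AgNO3.
- O-Alkylation of that salt with benzyl bromide in Et2O would give 4. Because C1 and C3 of F5 are both bonded to C2 and C4, its two oxygens are equivalent and only one benzyl ether can form.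

**Step 9.**
- What may go wrong: MnO2 may oxidise the very electron-rich free phenol alongside the carbinol, and part of the ynone may close in the 5-exo mode before the amine has added.
- Fallback: it sets out from 16, leaves 17 aside and comes back to the route at 20, passing through 18 and 19 in the flask. The phenol of 16 would be acetylated (Ac2O, pyridine, DMAP) to 3-(benzyloxy)-6-[1-(tert-butyldimethylsilyloxy)-3-(3,4-dimethoxyphenyl)prop-2-yn-1-yl]-2,4,5-trimethoxyphenyl acetate F6.
- Desilylation under weakly acidic fluoride (HF·pyridine, THF) would give 3-(benzyloxy)-6-[3-(3,4-dimethoxyphenyl)-1-hydroxyprop-2-yn-1-yl]-2,4,5-trimethoxyphenyl acetate F7.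
- MnO2 oxidation with the phenol masked would give 3-(benzyloxy)-6-[3-(3,4-dimethoxyphenyl)prop-2-ynoyl]-2,4,5-trimethoxyphenyl acetate F8.
- Diethylamine in EtOH would then remove the acetate by aminolysis and close ring C through 19 to 20.

**Step 10.**
- What may go wrong: the C2=C3 bond may be reduced to the flavanone, or the benzyl ether, flanked by two methoxy groups, may cleave slowly and invite forcing conditions.
- Fallback: it sets out from 20 and ends at 21, replacing hydrogenolysis by acidolysis (CF3CO2H, pentamethylbenzene as cation trap, CH2Cl2, rt). This uses no hydrogen and no chelating Lewis acid, so the C2=C3 bond is not exposed to reduction and the 5-methoxy group is spared. No new compound lies on the way.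

## Further compounds

F1 | step 7 | 4-(benzyloxy)-3,5-dimethoxybenzaldehyde | COc1cc(C=O)cc(OC)c1OCc1ccccc1
F2 | step 7 | 4-(benzyloxy)-2,6-dibromo-3,5-dimethoxybenzaldehyde | COc1c(Br)c(C=O)c(Br)c(OC)c1OCc1ccccc1
F3 | step 7 | 4-(benzyloxy)-2,3,5,6-tetramethoxybenzaldehyde | COc1c(OC)c(C=O)c(OC)c(OC)c1OCc1ccccc1
F4 | step 7 | 4-(benzyloxy)-2-hydroxy-3,5,6-trimethoxybenzaldehyde | COc1c(O)c(C=O)c(OC)c(OC)c1OCc1ccccc1
F5 | step 3 | 3-hydroxy-2,4-dimethoxycyclobut-2-en-1-one (racemic) | O=C1C(OC)=C(O)C1OC
F6 | step 9 | 3-(benzyloxy)-6-[1-(tert-butyldimethylsilyloxy)-3-(3,4-dimethoxyphenyl)prop-2-yn-1-yl]-2,4,5-trimethoxyphenyl acetate (racemic) | COc1ccc(C#CC(O[Si](C)(C)C(C)(C)C)c2c(OC(C)=O)c(OC)c(OCc3ccccc3)c(OC)c2OC)cc1OC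
F7 | step 9 | 3-(benzyloxy)-6-[3-(3,4-dimethoxyphenyl)-1-hydroxyprop-2-yn-1-yl]-2,4,5-trimethoxyphenyl acetate (racemic) | COc1ccc(C#CC(O)c2c(OC(C)=O)c(OC)c(OCc3ccccc3)c(OC)c2OC)cc1OC
F8 | step 9 | 3-(benzyloxy)-6-[3-(3,4-dimethoxyphenyl)prop-2-ynoyl]-2,4,5-trimethoxyphenyl acetate | COc1ccc(C#CC(=O)c2c(OC(C)=O)c(OC)c(OCc3ccccc3)c(OC)c2OC)cc1OC
F0 | step 10 | none | none
A1 | alternative 1 | 6,8-dibromo-2-(3,4-dimethoxyphenyl)-5,7-dihydroxy-4H-chromen-4-one | COc1ccc(-c2cc(=O)c3c(O)c(Br)c(O)c(Br)c3o2)cc1OC
A2 | alternative 1 | 2-(3,4-dimethoxyphenyl)-5,7-dihydroxy-6,8-dimethoxy-4H-chromen-4-one | COc1ccc(-c2cc(=O)c3c(O)c(OC)c(O)c(OC)c3o2)cc1OC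
A3 | alternative 2 | 5-(benzyloxy)-3,4-dimethoxy-2-(trimethylsilyl)phenyl trifluoromethanesulfonate | COc1c(OC)c(OCc2ccccc2)cc(OS(=O)(=O)C(F)(F)F)c1[Si](C)(C)C
A4 | alternative 2 | 3-(3,4-dimethoxyphenyl)prop-2-ynoic acid | COc1ccc(C#CC(=O)O)cc1OC
A5 | alternative 2 | 7-(benzyloxy)-2-(3,4-dimethoxyphenyl)-5,6-dimethoxy-4H-chromen-4-one | COc1ccc(-c2cc(=O)c3c(OC)c(OC)c(OCc4ccccc4)cc3o2)cc1OC
A6 | alternative 3 | 1-[4-(benzyloxy)-2,6-dibromo-3,5-dimethoxyphenyl]-3-(3,4-dimethoxyphenyl)propane-1,3-dione | COc1ccc(C(=O)CC(=O)c2c(Br)c(OC)c(OCc3ccccc3)c(OC)c2Br)cc1OC
A7 | alternative 3 | 7-(benzyloxy)-5-bromo-2-(3,4-dimethoxyphenyl)-6,8-dimethoxy-4H-chromen-4-one | COc1ccc(-c2cc(=O)c3c(Br)c(OC)c(OCc4ccccc4)c(OC)c3o2)cc1OC
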